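The route rests on disconnecting the C3–C4 bond of ring A: the cis-3β,4β-diol (secondary C3 carbinol, tertiary C4 carbinol carrying the α-methyl, O4 axial and syn to the C10 methyl) is the retron of a ketyl–carbonyl coupling. In one operation, SmI2 (divalent samarium) joins a C3 aldehyde to a C4 methyl ketone, closing ring A onto a preformed ring B and setting C3 and C4. The precursor is a ring-B cyclohexene carrying trans propanal (C10) and acetyl (C5) arms and a C7 triisopropylsilyl enol ether; its C5/C10 centres come from one catalytic asymmetric Diels–Alder reaction, and its aldehyde is unveiled last by hydroformylation. Ring-B oxidation and the two esters follow.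

Key step: step 7

Numbering: ring atoms carry eudesmane locants throughout (ring A = C1–C5 and C10, ring B = C5–C10); β is the face of the C10 methyl; bicyclic intermediates are named as 4,10-dimethyldecalins with these locants.

Remark: the facial sense of step 2 is assigned from the formyl C–H···O binding model for α-substituted enals on the (S)-oxazaborolidinium ion; if the antipode of 4 were to form, the (R)-catalyst would be used with nothing else changed.

Step 1
Reactants: 1 methyl vinyl ketone
Product: 2 2-(triisopropylsilyloxy)buta-1,3-diene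
Conditions: TIPSOTf, Et3N, CH2Cl2, 0 °C → rt
Reagents that add atoms: triisopropylsilyl trifluoromethanesulfonate, CC(C)[Si](OS(=O)(=O)C(F)(F)F)(C(C)C)C(C)C
Why: O-silylation of the methyl-side enol of the enone under soft enolisation (silyl dienol ether formation) gives the 2-silyloxydiene, and no stereocentre is formed.

Step 2
Reactants: 2 2-(triisopropylsilyloxy)buta-1,3-diene; 3 ethyl (E)-3-methyl-4-oxobut-2-enoate
Product: 4 ethyl (1R,6R)-6-formyl-6-methyl-3-(triisopropylsilyloxy)cyclohex-3-ene-1-carboxylate
Conditions: (S)-3,3-diphenyl-1-(2-methylphenyl)tetrahydro-1H,3H-pyrrolo[1,2-c][1,3,2]oxazaborole (20 mol %), HN(SO2CF3)2 (16 mol %), CH2Cl2, −78 °C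
Reagents that add atoms: none
Why: Enantioselective Diels–Alder reaction under chiral oxazaborolidinium catalysis: the cationic boron binds the formyl oxygen, the nucleophilic C1 of the diene bonds to the β-carbon (the CH bearing CO2Et) so that the silyloxy carbon ends para to the formyl-bearing carbon, the (E)-geometry is carried over suprafacially into the trans CHO/CO2Et relationship, and the catalyst leaves one face of the s-trans enal open, which sets C5 and C10 together.

Step 3
Reactants: 4 ethyl (1R,6R)-6-formyl-6-methyl-3-(triisopropylsilyloxy)cyclohex-3-ene-1-carboxylate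
Product: 5 ethyl (1R,6S)-6-ethenyl-6-methyl-3-(triisopropylsilyloxy)cyclohex-3-ene-1-carboxylate
Conditions: Ph3PCH3Br, KOt-Bu, THF, −78 → 0 °C
Reagents that add atoms: methyltriphenylphosphonium bromide, C[P+](c1ccccc1)(c1ccccc1)c1ccccc1.[Br-]
Why: Wittig methylenation: the unstabilised ylide attacks the non-enolisable neopentyl aldehyde far faster than the ester at low temperature, and the existing centres are untouched (the descriptor at the quaternary carbon changes by priority only).

Step 4
Reactants: 5 ethyl (1R,6S)-6-ethenyl-6-methyl-3-(triisopropylsilyloxy)cyclohex-3-ene-1-carboxylate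
Product: 6 (1R,6S)-6-ethenyl-N-methoxy-N,6-dimethyl-3-(triisopropylsilyloxy)cyclohex-3-ene-1-carboxamide
Conditions: MeNH(OMe)·HCl, i-PrMgCl, THF, −20 → 0 °C
Reagents that add atoms: N,O-dimethylhydroxylamine hydrochloride, CNOC.Cl
Why: Weinreb amide formation by aminolysis of the ester with the chloromagnesium amide of N,O-dimethylhydroxylamine, which runs below 0 °C and so should not epimerise the α-carbon (C5), while the vinyl group and the enol silane are inert.

Step 5
Reactants: 6 (1R,6S)-6-ethenyl-N-methoxy-N,6-dimethyl-3-(triisopropylsilyloxy)cyclohex-3-ene-1-carboxamide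
Product: 7 1-[(1R,6S)-6-ethenyl-6-methyl-3-(triisopropylsilyloxy)cyclohex-3-en-1-yl]ethan-1-one
Conditions: MeMgBr, THF, 0 °C; aq NH4Cl
Reagents that add atoms: methylmagnesium bromide, C[Mg]Br
Why: Weinreb ketone synthesis: the magnesium chelate of the tetrahedral adduct survives until aqueous work-up, so a single methyl group is delivered and the ketone is never exposed to the Grignard reagent.

Step 6
Reactants: 7 1-[(1R,6S)-6-ethenyl-6-methyl-3-(triisopropylsilyloxy)cyclohex-3-en-1-yl]ethan-1-one
Product: 8 3-[(1R,6R)-6-acetyl-1-methyl-4-(triisopropylsilyloxy)cyclohex-3-en-1-yl]propanal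
Conditions: Rh(acac)(CO)2 (1 mol %), Xantphos (4,5-bis(diphenylphosphino)-9,9-dimethylxanthene, 2 mol %), CO/H2 (1:1, 20 bar), toluene, 70 °C
Reagents that add atoms: carbon monoxide, [C-]#[O+]
Why: Rhodium-catalysed hydroformylation of the monosubstituted alkene: the branched aldehyde would have to form next to the quaternary carbon, so only the linear aldehyde is expected, the trisubstituted enol silane and the ketone do not react, and the neutral conditions leave the epimerisable C5 alone.

Step 7
Reactants: 8 3-[(1R,6R)-6-acetyl-1-methyl-4-(triisopropylsilyloxy)cyclohex-3-en-1-yl]propanal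
Product: 9 4α,10β-dimethyl-7-(triisopropylsilyloxy)-5αH-decal-7-ene-3β,4β-diol
Conditions: SmI2 (divalent samarium, 2.5 equiv), t-BuOH (2 equiv), THF (0.01 M), −78 °C → rt
Reagents that add atoms: none
Why: Single-electron transfer from SmI2 to the more easily reduced aldehyde gives a samarium-bound C3 ketyl that adds to the carbonyl carbon of the neighbouring C4 methyl ketone, and a second electron transfer turns the resulting alkoxy radical into the samarium diolate, which t-BuOH protonates. The closest known reaction type is the SmI2-promoted intramolecular ketone–aldehyde pinacol cyclisation that delivers cis-cyclohexane-1,2-diols. Ring A (C3–C2–C1–C10–C5–C4) closes in a 6-exo-trig ketyl addition through a chair in which both arms sit equatorial on ring B, so the new ring is trans-fused. C3 and C4 are set together: bridging of both oxygens by one trivalent samarium centre forces them cis, and the axial C10 methyl pushes the C4 methyl equatorial, so O4 becomes axial (β, syn to C10–CH3) and O3 equatorial (β). The step needs this diastereoselectivity and chemoselectivity for the two carbonyls over the C7 enol silane; the first rests on chelation plus the 1,3-diaxial methyl–methyl penalty, the second on the inertness of silyl enol ethers to SmI2, and high dilution suppresses intermolecular coupling.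

Step 8
Reactants: 9 4α,10β-dimethyl-7-(triisopropylsilyloxy)-5αH-decal-7-ene-3β,4β-diol
Product: 11 3β,4β-dihydroxy-4α,10β-dimethyl-8α-(triisopropylsilyloxy)-5αH-decalin-7-one, via silyloxy epoxide 10 (not isolated)
Conditions: mCPBA, CH2Cl2, −20 °C → rt
Reagents that add atoms: 3-chloroperoxybenzoic acid, OOC(=O)c1cccc(Cl)c1
Why: Rubottom oxidation: the peracid epoxidises the electron-rich enol silane from the α face, away from the axial C10 methyl that stands 1,3 to C8, and acid-promoted opening with 1,4-silyl shift gives the α-silyloxy ketone with O8 α (equatorial), which leaves O8 protected for the next step.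

Step 9
Reactants: 11 3β,4β-dihydroxy-4α,10β-dimethyl-8α-(triisopropylsilyloxy)-5αH-decalin-7-one; 12 isopropenylmagnesium bromide
Product: 13 4α,10β-dimethyl-7β-(prop-1-en-2-yl)-8α-(triisopropylsilyloxy)-5αH-decalin-3β,4β,7α-triol
Conditions: 12 (5 equiv), CeCl3 (anhydrous, 5 equiv), THF, −78 °C
Reagents that add atoms: none
Why: Organocerium 1,2-addition to the ketone: the bulky sp2 nucleophile should enter along the equatorial (β) trajectory, a preference reinforced by the equatorial C8 substituent, so that the new C7 hydroxyl is axial (α) and the isopropenyl group equatorial (β), while the weakly basic cerium reagent avoids enolisation and the two free hydroxyls only consume reagent as alkoxides.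

Step 10
Reactants: 13 4α,10β-dimethyl-7β-(prop-1-en-2-yl)-8α-(triisopropylsilyloxy)-5αH-decalin-3β,4β,7α-triol
Product: 15 4β-acetoxy-4α,10β-dimethyl-7β-(prop-1-en-2-yl)-8α-(triisopropylsilyloxy)-5αH-decalin-3β,7α-diol, via cyclic orthoacetate 14 (not isolated)
Conditions: MeC(OMe)3, PPTS (cat.), CH2Cl2, rt; then AcOH/H2O (4:1), rt
Reagents that add atoms: trimethyl orthoacetate, COC(C)(OC)OC; water, O
Why: Regioselective monoacetylation through a cyclic orthoester: only the cis-3,4-diol can form the five-membered orthoacetate, and its mild acid hydrolysis follows the stereoelectronic rule for axial/equatorial cis-diols on a chair (the C–O bond to the equatorial oxygen breaks), which puts the acetate on the axial tertiary O4 and frees the equatorial C3 hydroxyl without changing any stereocentre.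

Step 11
Reactants: 15 4β-acetoxy-4α,10β-dimethyl-7β-(prop-1-en-2-yl)-8α-(triisopropylsilyloxy)-5αH-decalin-3β,7α-diol; 16 angelic acid [(Z)-2-methylbut-2-enoic acid]
Product: 18 4β-acetoxy-3β-[(Z)-2-methylbut-2-enoyloxy]-4α,10β-dimethyl-7β-(prop-1-en-2-yl)-8α-(triisopropylsilyloxy)-5αH-decalin-7α-ol, via mixed anhydride 17 (not isolated)
Conditions: 16, 2,4,6-Cl3C6H2COCl, Et3N, toluene, rt; then 15, 80 °C
Reagents that add atoms: none
Why: Yamaguchi-type esterification with the preformed mixed anhydride and no nucleophilic catalyst, conditions under which the angeloyl group is transferred without Z-to-E isomerisation; the secondary equatorial C3 hydroxyl is acylated and the hindered tertiary C7 hydroxyl is not.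

Step 12
Reactants: 18 4β-acetoxy-3β-[(Z)-2-methylbut-2-enoyloxy]-4α,10β-dimethyl-7β-(prop-1-en-2-yl)-8α-(triisopropylsilyloxy)-5αH-decalin-7α-ol
Product: 19 4β-acetoxy-3β-[(Z)-2-methylbut-2-enoyloxy]-4α,10β-dimethyl-7β-(prop-1-en-2-yl)-5αH-decalin-7α,8α-diol
Conditions: Bu4NF, AcOH (1:1), THF, 0 °C → rt
Reagents that add atoms: none
Why: Fluoride-induced cleavage of the secondary silyl ether, buffered with acetic acid so that the acetate and the angelate should neither migrate nor hydrolyse.

Step 13
Reactants: 19 4β-acetoxy-3β-[(Z)-2-methylbut-2-enoyloxy]-4α,10β-dimethyl-7β-(prop-1-en-2-yl)-5αH-decalin-7α,8α-diol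
Product: 20 (3S,4R,5R,7S,10R)-4-acetoxy-7-hydroxy-8-oxoeudesm-11-en-3-yl (Z)-2-methylbut-2-enoate (CNP0381775.1)
Conditions: IBX, DMSO, rt
Reagents that add atoms: none
Why: IBX oxidation of the secondary C8 alcohol to the ketone: this reagent converts 1,2-diols into α-ketols without C–C cleavage, the tertiary C7 hydroxyl cannot be oxidised, and the C8 relay centre disappears, which leaves the five stereocentres of the target.

Compound list
1 | methyl vinyl ketone | CC(=O)C=C | starting material
2 | 2-(triisopropylsilyloxy)buta-1,3-diene | C=CC(=C)O[Si](C(C)C)(C(C)C)C(C)C | intermediate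
3 | ethyl (E)-3-methyl-4-oxobut-2-enoate | CCOC(=O)/C=C(C)/C=O | starting material
4 | ethyl (1R,6R)-6-formyl-6-methyl-3-(triisopropylsilyloxy)cyclohex-3-ene-1-carboxylate (CHO trans to CO2Et) | O=C[C@]1(C)CC=C(O[Si](C(C)C)(C(C)C)C(C)C)C[C@H]1C(=O)OCC | intermediate
5 | ethyl (1R,6S)-6-ethenyl-6-methyl-3-(triisopropylsilyloxy)cyclohex-3-ene-1-carboxylate | C=C[C@]1(C)CC=C(O[Si](C(C)C)(C(C)C)C(C)C)C[C@H]1C(=O)OCC | intermediate
6 | (1R,6S)-6-ethenyl-N-methoxy-N,6-dimethyl-3-(triisopropylsilyloxy)cyclohex-3-ene-1-carboxamide | C=C[C@]1(C)CC=C(O[Si](C(C)C)(C(C)C)C(C)C)C[C@H]1C(=O)N(C)OC | intermediate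
7 | 1-[(1R,6S)-6-ethenyl-6-methyl-3-(triisopropylsilyloxy)cyclohex-3-en-1-yl]ethan-1-one | C=C[C@]1(C)CC=C(O[Si](C(C)C)(C(C)C)C(C)C)C[C@H]1C(C)=O | intermediate
8 | 3-[(1R,6R)-6-acetyl-1-methyl-4-(triisopropylsilyloxy)cyclohex-3-en-1-yl]propanal (key-step precursor; propanal and acetyl arms trans) | O=CCC[C@]1(C)CC=C(O[Si](C(C)C)(C(C)C)C(C)C)C[C@H]1C(C)=O | intermediate
9 | 4α,10β-dimethyl-7-(triisopropylsilyloxy)-5αH-decal-7-ene-3β,4β-diol (key-step product; trans-decalin, O4 axial, O3 equatorial) | CC(C)[Si](C(C)C)(C(C)C)OC1=CC[C@@]2(C)CC[C@H](O)[C@](C)(O)[C@@H]2C1 | intermediate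
10 | 7α,8α-epoxy-4α,10β-dimethyl-7β-(triisopropylsilyloxy)-5αH-decalin-3β,4β-diol (silyloxy epoxide) | CC(C)[Si](C(C)C)(C(C)C)O[C@]12O[C@H]1C[C@@]3(C)CC[C@H](O)[C@](C)(O)[C@@H]3C2 | intermediate
11 | 3β,4β-dihydroxy-4α,10β-dimethyl-8α-(triisopropylsilyloxy)-5αH-decalin-7-one | O=C1C[C@@H]2[C@](C)(CC[C@H](O)[C@]2(C)O)C[C@@H]1O[Si](C(C)C)(C(C)C)C(C)C | intermediate
12 | isopropenylmagnesium bromide | C=C(C)[Mg]Br | starting material
13 | 4α,10β-dimethyl-7β-(prop-1-en-2-yl)-8α-(triisopropylsilyloxy)-5αH-decalin-3β,4β,7α-triol | C=C(C)[C@@]1(O)C[C@@H]2[C@](C)(CC[C@H](O)[C@]2(C)O)C[C@@H]1O[Si](C(C)C)(C(C)C)C(C)C | intermediate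
14 | 3β,4β-O-(1-methoxyethylidene) derivative of 13 (cyclic methyl orthoacetate, both epimers at the orthoester carbon) | C=C(C)[C@@]1(O)C[C@@H]2[C@](C)(CC[C@@H]3OC(C)(OC)O[C@]23C)C[C@@H]1O[Si](C(C)C)(C(C)C)C(C)C | intermediate
15 | 4β-acetoxy-4α,10β-dimethyl-7β-(prop-1-en-2-yl)-8α-(triisopropylsilyloxy)-5αH-decalin-3β,7α-diol | C=C(C)[C@@]1(O)C[C@@H]2[C@](C)(CC[C@H](O)[C@]2(C)OC(C)=O)C[C@@H]1O[Si](C(C)C)(C(C)C)C(C)C | intermediate
16 | angelic acid, (Z)-2-methylbut-2-enoic acid | C/C=C(/C)C(=O)O | starting material
17 | (Z)-2-methylbut-2-enoic 2,4,6-trichlorobenzoic anhydride | C/C=C(/C)C(=O)OC(=O)c1c(Cl)cc(Cl)cc1Cl | intermediate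
18 | 4β-acetoxy-3β-[(Z)-2-methylbut-2-enoyloxy]-4α,10β-dimethyl-7β-(prop-1-en-2-yl)-8α-(triisopropylsilyloxy)-5αH-decalin-7α-ol | C=C(C)[C@@]1(O)C[C@@H]2[C@](C)(CC[C@H](OC(=O)/C(C)=C\C)[C@]2(C)OC(C)=O)C[C@@H]1O[Si](C(C)C)(C(C)C)C(C)C | intermediate
19 | 4β-acetoxy-3β-[(Z)-2-methylbut-2-enoyloxy]-4α,10β-dimethyl-7β-(prop-1-en-2-yl)-5αH-decalin-7α,8α-diol | C=C(C)[C@@]1(O)C[C@@H]2[C@](C)(CC[C@H](OC(=O)/C(C)=C\C)[C@]2(C)OC(C)=O)C[C@@H]1O | intermediate
20 | (3S,4R,5R,7S,10R)-4-acetoxy-7-hydroxy-8-oxoeudesm-11-en-3-yl (Z)-2-methylbut-2-enoate (3β-angelate, 4β-acetate, 7α-OH, 7β-isopropenyl, 5α-H, 10β-CH3) | C=C(C)[C@@]1(O)C[C@@H]2[C@](C)(CC[C@H](OC(=O)/C(C)=C\C)[C@]2(C)OC(C)=O)CC1=O | target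

Total step count: 13. Longest linear sequence: 13 steps (1 → 20); compounds 3, 12 and 16 enter as purchased materials.

Steps most likely to fail

Step 7. The ketyl may close without chelation, giving the trans diol or the α,α-cis diol, or the aldehyde may simply be reduced before the C–C bond forms. The fallback sets out from 8 and forms the same C3–C4 bond by two-electron umpolung instead of a ketyl. An N-heterocyclic-carbene-catalysed intramolecular crossed acyloin reaction (3-benzyl-5-(2-hydroxyethyl)-4-methylthiazolium chloride, DBU, t-BuOH, 40 °C) would add the aldehyde carbon to the methyl ketone and give the ring-A ketol 4β-hydroxy-4α,10β-dimethyl-7-(triisopropylsilyloxy)-5αH-decal-7-en-3-one F1. Reduction of F1 with NaBH4 (MeOH, −40 °C), with hydride entering axially from the α face, would then give the equatorial 3β-alcohol and so come back to the route at diol 9.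

Step 9. Facial selectivity at C7 may be poor, with part of the isopropenyl reagent entering axially and giving the C7 epimer. The fallback sets out from 11 and splits the operation in two. 2-Lithio-2-(phenylselanyl)propane (from 2,2-bis(phenylselanyl)propane and n-BuLi, THF, −78 °C) is a much bulkier tertiary sp3 nucleophile that adds to cyclohexanones almost only along the equatorial path. It would give the β-hydroxy selenide 4α,10β-dimethyl-7β-[2-(phenylselanyl)propan-2-yl]-8α-(triisopropylsilyloxy)-5αH-decalin-3β,4β,7α-triol F2. Oxidation (H2O2, pyridine, CH2Cl2, 0 °C → rt) and syn-elimination of the selenoxide towards a methyl group would unveil the isopropenyl group and come back to the route at triol 13.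

Step 11. The prolonged heating needed for the hindered C3 hydroxyl may isomerise the activated angelate to the tiglate, and the acetyl group may migrate from O4 to O3. The fallback sets out from 15 and builds the Z-alkene on the molecule instead of transferring it. Esterification with 2-[bis(2,2,2-trifluoroethoxy)phosphoryl]propanoic acid (EDC·HCl, DMAP cat., CH2Cl2, 0 °C) would be fast and would give the 3β-{2-[bis(2,2,2-trifluoroethoxy)phosphoryl]propanoyloxy} ester F3. A Still–Gennari olefination of F3 with acetaldehyde (KN(SiMe3)2, 18-crown-6, THF, −78 °C) would then form the (Z)-2-methylbut-2-enoate and come back to the route at 18.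

Further compounds
F1 | step 7 | 4β-hydroxy-4α,10β-dimethyl-7-(triisopropylsilyloxy)-5αH-decal-7-en-3-one | CC(C)[Si](C(C)C)(C(C)C)OC1=CC[C@@]2(C)CCC(=O)[C@](C)(O)[C@@H]2C1
F2 | step 9 | 4α,10β-dimethyl-7β-[2-(phenylselanyl)propan-2-yl]-8α-(triisopropylsilyloxy)-5αH-decalin-3β,4β,7α-triol | CC(C)([Se]c1ccccc1)[C@@]1(O)C[C@@H]2[C@](C)(CC[C@H](O)[C@]2(C)O)C[C@@H]1O[Si](C(C)C)(C(C)C)C(C)C
F3 | step 11 | 3β-{2-[bis(2,2,2-trifluoroethoxy)phosphoryl]propanoyloxy} analogue of 18 (both epimers at the phosphonate α-carbon) | C=C(C)[C@@]1(O)C[C@@H]2[C@](C)(CC[C@H](OC(=O)C(C)P(=O)(OCC(F)(F)F)OCC(F)(F)F)[C@]2(C)OC(C)=O)C[C@@H]1O[Si](C(C)C)(C(C)C)C(C)C
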